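At the 15 min reading the dawn run stands at 0.3801 M of product, and the stretch from 6.7 min has added 0.0354 M, although the one-to-one overall equation leaves 0.420 M of starting material and, on paper, 1.62 M of partner.

| flask | starting material | partner | time |
|---|---|---|---|
| dawn | 0.800 M | 2.00 M |  |
| winter | 0.400 M | 1.60 M |  |
| midnight | 1.60 M | 2.00 M |  |
| summer | 0.800 M | 0.400 M | 15 min |

- dawn run (time / min: [product] / M): 0.60: 0.1342; 1.3: 0.2020; 3.0: 0.2846; 6.7: 0.3447; 15: 0.3801
- winter run (time / min: [product] / M): 0.60: 0.0766; 1.3: 0.1150; 3.0: 0.1645; 6.7: 0.2028; 15: 0.2367
- midnight run (time / min: [product] / M): 0.60: 0.2080; 1.3: 0.3091; 3.0: 0.4265; 6.7: 0.5043; 15: 0.5370

(standard deviation of a reading: 0.002 M)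

1. reaction order in [starting material] at the outset, round the charge of the dawn run, defined at two percent of the starting material turned into product (one fixed amount of product, the same in the runs compared)
2. reaction order in [partner] at the outset, round the charge of the dawn run, defined at two percent of the starting material turned into product
3. product in the summer run at 15 min, as a share of the starting material charged

- Overall: starting material + partner -> product.
- Constant volume, constant temperature.
- What is held in complexes is read along with the free species.
- An order is taken over about fifteen percent of the charge, up and down.

The summer run is the near neighbour of dawn, with the same starting material but less partner. My own reckoning supposes that partner leaves by a second path, which goes with the square of its level. At partner level R, the share taken into product is then c/(c + R), and summing that share as partner falls from its charge R gives the product P: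

P = c·ln(1 + R/c)

Solving this for the dawn reading by repeated substitution gives

c = 0.139 M

This c is the tie level, the partner concentration at which the two paths take partner equally fast, a selectivity factor in concentration units. You can carry it to summer because the charges of starting material match. The opening share of partner going to product is 6.51 % at the dawn charge and 25.8 % at the summer charge, so on this reckoning summer sends a larger share of its partner to product than dawn. The rule still puts summer's product lower than the dawn reading:

P = 0.189 M, which is 23.6 % of the starting material

The forecast gives orders of 0.68 in starting material and 0.25 in partner, and 24 % for the summer run, on different grounds: “a hidden catalyst dying with time, plus saturation kinetics”.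

The summer run gives 24.6 % at 15 min. Round the charge of the dawn run, the order at the outset is 0.69 in starting material, against the forecast's 0.68, and 0.91 in partner, against the forecast's 0.25.

    starting material + partner ⇌ intermediate, settled at all times (0.2710 M⁻¹)
    starting material + partner → product (0.8160 M⁻¹ min⁻¹)
    2 partner → lost reagent (0.6960 M⁻¹ min⁻¹)
    2 starting material ⇌ idle substrate dimer, settled at all times (3.210 M⁻¹)

The path from partner to lost reagent moves the readings by 220 in units of the scatter (root mean square). Put through the rule, the summer product of 0.197 M returns a tie level of 0.152 M, beside 0.139 M from the dawn run. For the midnight run, scaling c by its rate ratio to dawn of 1.6 gives 0.218 M, and the rule then gives 0.506 M, where the 15 min reading is 0.5370 M.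

All runs are simulated on assumed constants, noise included.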